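**Plan**

- Retrosynthesis: the 2-aminopyrimidine is opened at N1'–C6' and N3'–C4' (guanidine leaves). The ynone left behind is cut at C4'–C5' and at indole C3–C4', giving a 3-iodoindole, carbon monoxide and trimethylsilylacetylene.
- Enabling feature: pyrimidine C4' is a lone carbon at the ketone oxidation level, bonded only to indole C3, to C5' and to N3'. Such a carbon can be delivered as CO between an indol-3-yl–palladium species and an acetylide.
- Forward order: the indole (benzene ring and pyrrole ring) is bought with both bromines in place. C3 is iodinated and N1 is Boc-protected. The carbonylative alkynylation attaches the C4'–C5'–C6' chain without closing a ring. Guanidine then closes the pyrimidine, the only ring made, while the silyl and Boc groups are lost in the same flask.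
- Stereochemistry: the target has no stereocentre and none is created on the way.

Key step: step 3

Assumption: 5,6-dibromo-1H-indole is treated as a catalogue compound, and CO is supplied from a balloon at one atmosphere.

**Route**

Step 1
Reactants: 1 5,6-dibromo-1H-indole
Product: 2 5,6-dibromo-3-iodo-1H-indole
Conditions: I2 (1.05 equiv), KOH (2.5 equiv), DMF, rt, 1 h, dark; poured into aq. NaHSO3/NH3, filtered, dried in vacuo, used at once
Reagents that add atoms: iodine, II
Why: Electrophilic aromatic iodination of the indole (as its potassium salt) should occur only at C3, the enamine-like and most nucleophilic carbon, because the benzene ring is deactivated by the two bromines.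

Step 2
Reactants: 2 5,6-dibromo-3-iodo-1H-indole
Product: 3 tert-butyl 5,6-dibromo-3-iodoindole-1-carboxylate
Conditions: Boc2O (1.3 equiv), DMAP (10 mol%), CH2Cl2, rt, 2 h
Reagents that add atoms: di-tert-butyl dicarbonate, CC(C)(C)OC(=O)OC(=O)OC(C)(C)C
Why: DMAP-catalysed N-acylation of the indole N–H by the anhydride (carbamate formation) is fast and leaves the C–I and C–Br bonds alone, and the carbamate makes the light- and acid-sensitive 3-iodide storable.

Step 3
Reactants: 3 tert-butyl 5,6-dibromo-3-iodoindole-1-carboxylate, 4 carbon monoxide, 5 trimethylsilylacetylene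
Product: 6 tert-butyl 5,6-dibromo-3-[3-(trimethylsilyl)prop-2-ynoyl]indole-1-carboxylate
Conditions: PdCl2(PPh3)2 (5 mol%), CuI (2 mol%), Et3N (2 equiv), CO (1 atm, balloon), THF, rt, 48 h; 5 (1.5 equiv) added last and slowly to the CO-saturated solution
Reagents that add atoms: none
Why: Zerovalent palladium, formed in the flask from the divalent precatalyst PdCl2(PPh3)2, inserts into the C3–I bond of 3; CO then coordinates and the indol-3-yl group migrates onto it to give the acylpalladium iodide (C3–C4'), which takes the acetylide from the copper acetylide made from 5, CuI and Et3N and reductively eliminates the ynone (C4'–C5'). This is a carbonylative Sonogashira coupling, a reaction type established for N-acyl 3-iodoindoles under one atmosphere of CO. No ring closes and no stereocentre is formed; the step only joins the three-carbon chain at the oxidation level the pyrimidine needs. Two selectivities are required: insertion at C–I in preference to the two C–Br bonds, which the much weaker C3–I bond and room temperature should secure, and CO insertion ahead of direct alkynylation, which the electron-rich indol-3-yl ligand (fast migration to CO), the CO-saturated solution and the slow addition of 5 should secure. The Boc group keeps the iodide stable and keeps the indole nitrogen out of the copper chemistry.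

Step 4
Reactants: 6 tert-butyl 5,6-dibromo-3-[3-(trimethylsilyl)prop-2-ynoyl]indole-1-carboxylate, 7 guanidine hydrochloride
Product: 11 meridianin F (4-(5,6-dibromo-1H-indol-3-yl)pyrimidin-2-amine), via terminal ynone 8 (not isolated), via guanidine enaminone 9 (not isolated), via N-Boc meridianin F 10 (not isolated)
Conditions: 7 (2.5 equiv), Na2CO3·10H2O (3 equiv), t-BuOH/MeCN 1:1, 80 °C, 24 h
Reagents that add atoms: none
Why: In this ynone–guanidine cyclocondensation the carbonate medium removes the alkynyl silyl group, free guanidine adds in Michael fashion to C6' of the terminal ynone (N1'–C6'), its second nitrogen attacks the C4' ketone in a 6-exo-trig addition followed by dehydration (N3'–C4') to give the aromatic 2-aminopyrimidine, and the hot basic, water-containing medium hydrolyses the electron-poor N-indolyl carbamate, the exact order of these events being immaterial because every path converges on 11.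

**Compound list**

1 | 5,6-dibromo-1H-indole | Brc1cc2cc[nH]c2cc1Br | starting material
2 | 5,6-dibromo-3-iodo-1H-indole | Ic1c[nH]c2cc(Br)c(Br)cc12 | intermediate
3 | tert-butyl 5,6-dibromo-3-iodoindole-1-carboxylate | CC(C)(C)OC(=O)n1cc(I)c2cc(Br)c(Br)cc21 | intermediate
4 | carbon monoxide | [C-]#[O+] | starting material
5 | trimethylsilylacetylene | C#C[Si](C)(C)C | starting material
6 | tert-butyl 5,6-dibromo-3-[3-(trimethylsilyl)prop-2-ynoyl]indole-1-carboxylate | CC(C)(C)OC(=O)n1cc(C(=O)C#C[Si](C)(C)C)c2cc(Br)c(Br)cc21 | intermediate
7 | guanidine hydrochloride | NC(N)=N.Cl | starting material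
8 | tert-butyl 5,6-dibromo-3-(prop-2-ynoyl)indole-1-carboxylate | CC(C)(C)OC(=O)n1cc(C(=O)C#C)c2cc(Br)c(Br)cc21 | intermediate
9 | tert-butyl 5,6-dibromo-3-[(2Z)-3-(carbamimidoylamino)prop-2-enoyl]indole-1-carboxylate | CC(C)(C)OC(=O)n1cc(C(=O)/C=C\NC(N)=N)c2cc(Br)c(Br)cc21 | intermediate
10 | tert-butyl 3-(2-aminopyrimidin-4-yl)-5,6-dibromoindole-1-carboxylate | CC(C)(C)OC(=O)n1cc(-c2ccnc(N)n2)c2cc(Br)c(Br)cc21 | intermediate
11 | meridianin F, 4-(5,6-dibromo-1H-indol-3-yl)pyrimidin-2-amine | Nc1nccc(-c2c[nH]c3cc(Br)c(Br)cc23)n1 | target

**Step count**

Total step count: 4. Longest linear sequence: 4 steps (1 → 2 → 3 → 6 → 11).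

**Steps most likely to fail**

1. Step 3 (key step). Direct, non-carbonylative alkynylation may outrun CO insertion, or turnover may be so slow that warming becomes necessary and oxidative addition at the C–Br bonds begins. The fallback takes C4' from DMF and avoids both the iodide and the CO. Setting out from 1, Vilsmeier–Haack formylation (POCl3, DMF, 0 to 40 °C) would give the iminium salt N-[(5,6-dibromo-1H-indol-3-yl)methylidene]-N-methylmethanaminium chloride F1. Aqueous NaOH work-up would hydrolyse it to 5,6-dibromo-1H-indole-3-carbaldehyde F2. Boc2O with catalytic DMAP would convert this into tert-butyl 5,6-dibromo-3-formylindole-1-carboxylate F3. Commercial lithium (trimethylsilyl)acetylide (LiC≡CSiMe3) in THF at −78 °C would add to the aldehyde to give racemic tert-butyl 5,6-dibromo-3-[1-hydroxy-3-(trimethylsilyl)prop-2-yn-1-yl]indole-1-carboxylate F4. MnO2 in CH2Cl2 at rt would oxidise this propargylic alcohol, removing its stereocentre, and the sequence rejoins the route at 6.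

2. Step 4. Early desilylation may expose the terminal ynone to oligomerisation before the sparingly soluble guanidine adds, and Boc loss may stay incomplete, giving mixtures. The fallback stores the three-carbon electrophile as a stable vinylogous amide first. Setting out from 6, dimethylamine (2 M in THF, 1.2 equiv) in MeOH at rt should desilylate (through 8) and add in conjugate fashion to give tert-butyl 5,6-dibromo-3-[(2E)-3-(dimethylamino)prop-2-enoyl]indole-1-carboxylate F5. Heating F5 with 7 and K2CO3 in 2-methoxyethanol/water (10:1) at 115 °C should exchange dimethylamine for guanidine (through 9), cyclodehydrate (through 10) and hydrolyse the carbamate. This is the classical enaminone–guanidine pyrimidine synthesis, and it arrives at 11.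

3. Step 1. The unprotected 3-iodoindole may lose iodine and oligomerise during isolation and drying (light, trace acid). The fallback reverses the order so that no N–H iodide is ever handled. Setting out from 1, Boc2O with catalytic DMAP in CH2Cl2 would give tert-butyl 5,6-dibromoindole-1-carboxylate F6. N-Iodosuccinimide with catalytic CF3CO2H in MeCN at rt in the dark should iodinate the enecarbamate C2=C3 bond at C3, by analogy with the C3-bromination of N-acyl indoles with N-bromosuccinimide. This comes back to the route at 3.

**Further compounds**

F1 | step 3 | N-[(5,6-dibromo-1H-indol-3-yl)methylidene]-N-methylmethanaminium chloride | C[N+](C)=Cc1c[nH]c2cc(Br)c(Br)cc12.[Cl-]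
F2 | step 3 | 5,6-dibromo-1H-indole-3-carbaldehyde | O=Cc1c[nH]c2cc(Br)c(Br)cc12
F3 | step 3 | tert-butyl 5,6-dibromo-3-formylindole-1-carboxylate | CC(C)(C)OC(=O)n1cc(C=O)c2cc(Br)c(Br)cc21
F4 | step 3 | tert-butyl 5,6-dibromo-3-[1-hydroxy-3-(trimethylsilyl)prop-2-yn-1-yl]indole-1-carboxylate (racemic) | CC(C)(C)OC(=O)n1cc(C(O)C#C[Si](C)(C)C)c2cc(Br)c(Br)cc21
F5 | step 4 | tert-butyl 5,6-dibromo-3-[(2E)-3-(dimethylamino)prop-2-enoyl]indole-1-carboxylate | CC(C)(C)OC(=O)n1cc(C(=O)/C=C/N(C)C)c2cc(Br)c(Br)cc21
F6 | step 1 | tert-butyl 5,6-dibromoindole-1-carboxylate | CC(C)(C)OC(=O)n1ccc2cc(Br)c(Br)cc21
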